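Everything rests on cutting the crowded diaryl ether bond between C2 of ring C (the 1,2,3-trisubstituted ring) and the oxygen on ring D (the meta-bridged ring). The key step exploits that C2 lies ortho to the C3 hydroxyl. With a formyl group at C3 and fluorine at C2, one intramolecular SNAr closes the 18-membered ring, makes the most hindered bond and needs no protecting group. Its precursor is an open-chain four-ring fluoro dialdehyde with a single free phenol. Ring B, whose hydroxyl is also ortho to an ether oxygen, is built by the same logic. A final double Baeyer–Villiger oxidation converts both activating formyl groups into the two phenols.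

Key step: step 4

Remark on the chemistry:
- Ring A is the para-bridged ring.
- Ring B carries OH para to its CH2CH2 chain.
- Ring C carries its chain at C1, the ether oxygen at C2 and OH at C3.
- Ring D is the meta-bridged ring.
- The target has no stereocentre.
- 3-Vinylphenol is taken as a catalogue compound.

Step 1
Reactants: 1 4-acetoxystyrene; 2 3-bromo-2-fluorobenzaldehyde
Product: 5 2-fluoro-3-[2-(4-hydroxyphenyl)ethyl]benzaldehyde, via B-alkyl-9-BBN adduct 3 (not isolated), via bibenzyl acetate 4 (not isolated)
Conditions: 1, 9-BBN (1.1 equiv), THF, 0 °C to rt; aq K3PO4, then 2, Pd(dppf)Cl2 (3 mol %), THF/H2O, 60 °C; then MeOH, rt; non-oxidative work-up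
Reagents that add atoms: 9-BBN, B1C2CCCC1CCC2 (its boron framework is held only by 3; 5 keeps only hydrogen from it)
Why: Anti-Markovnikov hydroboration of the styrene followed by B-alkyl Suzuki–Miyaura coupling at the C–Br bond of 2 builds the CH2CH2 bridge directly; the aldehyde should be spared because aqueous base destroys residual B–H and ties the borane up as its hydroxyborate before 2 is added, and base-catalysed methanolysis then removes the labile aryl acetate in the same flask.

Step 2
Reactants: 5 2-fluoro-3-[2-(4-hydroxyphenyl)ethyl]benzaldehyde; 6 4-bromo-2-fluorobenzaldehyde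
Product: 7 4-bromo-2-{4-[2-(2-fluoro-3-formylphenyl)ethyl]phenoxy}benzaldehyde
Conditions: 6 (1.3 equiv), K2CO3, DMF, 80 °C
Reagents that add atoms: none
Why: In this intermolecular SNAr the fluoride of 6 is unhindered and further activated by the meta bromine, whereas the fluoride of 5 is flanked by its alkyl chain, so the phenoxide of 5 should attack 6 and leave its own C–F bond untouched for step 4.

Step 3
Reactants: 7 4-bromo-2-{4-[2-(2-fluoro-3-formylphenyl)ethyl]phenoxy}benzaldehyde; 8 3-vinylphenol
Product: 10 2-{4-[2-(2-fluoro-3-formylphenyl)ethyl]phenoxy}-4-[2-(3-hydroxyphenyl)ethyl]benzaldehyde (seco-phenol), via O,C-bis(9-BBN) adduct 9 (not isolated)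
Conditions: 8, 9-BBN (2.2 equiv), THF, 0 °C to rt; aq K3PO4, then 7, Pd(dppf)Cl2 (5 mol %), THF/H2O, 60 °C; non-oxidative work-up
Reagents that add atoms: 9-BBN, B1C2CCCC1CCC2 (its boron framework is held only by 9; 10 keeps only hydrogen from it)
Why: One equivalent of 9-BBN borylates the phenol oxygen and the second hydroborates the vinyl group, after which B-alkyl Suzuki–Miyaura coupling at the C–Br bond para to the ring B formyl group attaches ring D, the O–B bond hydrolyses in the aqueous base, and the hindered C–F bond stays inert in aqueous THF at this temperature.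

Step 4
Reactants: 10 seco-phenol
Product: 11 macrocyclic dialdehyde (marchantin C ring system with CHO in place of the OH on ring B and of the OH at C3 of ring C)
Conditions: Cs2CO3, 4 Å MS, degassed DMSO, 110 °C, syringe-pump addition of 10 (final 0.002 M), Ar
Reagents that add atoms: none
Why: Cs2CO3 converts the only phenol of 10 (ring D) into its caesium phenoxide, which adds to C2 of ring C to give a Meisenheimer anion whose charge is delocalised into the ortho formyl group at C3, and loss of fluoride restores aromaticity (addition–elimination SNAr). The closest known reaction type is the intramolecular SNAr cycloetherification of ortho-activated aryl fluorides used for macrocyclic diaryl ethers, together with the routine coupling of phenols with 2-fluorobenzaldehydes. The single ring formed is the 18-membered cyclophane, closed in a formally 18-exo-trig addition because the C2=C3 bond that takes up the charge lies outside the new ring. No stereocentre is created. Cyclisation must beat oligomerisation, which slow addition into a large volume of hot DMSO and the two flexible CH2CH2 hinges should secure, and attack must occur at C–F only: 10 holds one phenol and one fluoride, and displacement of the aryloxy group ortho to the ring B aldehyde is disfavoured by its far poorer leaving-group ability and by the strained nine-membered ring it would give. Fluorine is the smallest leaving group available for the crowded C2 position, and DMSO is preferred to DMF so that no dimethylamine can compete for the fluoride.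

Step 5
Reactants: 11 macrocyclic dialdehyde
Product: 13 marchantin C, via macrocyclic bis(formate) 12 (not isolated)
Conditions: mCPBA (3 equiv), CH2Cl2, 0 °C to rt; aq Na2S2O3/NaHCO3 wash; then MeOH, cat. K2CO3, rt
Reagents that add atoms: mCPBA, O=C(OO)c1cccc(Cl)c1
Why: In this double Baeyer–Villiger oxidation (Dakin-type outcome) the aryl group of each Criegee adduct, made electron-rich by its ortho aryloxy substituent, should migrate in preference to hydrogen, and mild methanolysis of the two aryl formates releases both phenols only after the peracid has been removed.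

Compound list
1 | 4-acetoxystyrene (4-vinylphenyl acetate) | C=Cc1ccc(OC(C)=O)cc1 | starting material
2 | 3-bromo-2-fluorobenzaldehyde | O=Cc1cccc(Br)c1F | starting material
3 | 4-[2-(9-borabicyclo[3.3.1]nonan-9-yl)ethyl]phenyl acetate | CC(=O)Oc1ccc(CCB2C3CCCC2CCC3)cc1 | intermediate
4 | 4-[2-(2-fluoro-3-formylphenyl)ethyl]phenyl acetate | CC(=O)Oc1ccc(CCc2cccc(C=O)c2F)cc1 | intermediate
5 | 2-fluoro-3-[2-(4-hydroxyphenyl)ethyl]benzaldehyde | Oc1ccc(CCc2cccc(C=O)c2F)cc1 | intermediate
6 | 4-bromo-2-fluorobenzaldehyde | O=Cc1ccc(Br)cc1F | starting material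
7 | 4-bromo-2-{4-[2-(2-fluoro-3-formylphenyl)ethyl]phenoxy}benzaldehyde | O=Cc1ccc(Br)cc1Oc1ccc(CCc2cccc(C=O)c2F)cc1 | intermediate
8 | 3-vinylphenol | C=Cc1cccc(O)c1 | starting material
9 | 9-{3-[2-(9-borabicyclo[3.3.1]nonan-9-yl)ethyl]phenoxy}-9-borabicyclo[3.3.1]nonane | B1(Oc2cccc(CCB3C4CCCC3CCC4)c2)C2CCCC1CCC2 | intermediate
10 | 2-{4-[2-(2-fluoro-3-formylphenyl)ethyl]phenoxy}-4-[2-(3-hydroxyphenyl)ethyl]benzaldehyde (seco-phenol) | O=Cc1ccc(CCc2cccc(O)c2)cc1Oc1ccc(CCc2cccc(C=O)c2F)cc1 | intermediate
11 | macrocyclic dialdehyde (marchantin C with both OH replaced by CHO) | O=Cc1ccc2cc1Oc1ccc(cc1)CCc1cccc(C=O)c1Oc1cccc(c1)CC2 | intermediate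
12 | macrocyclic bis(formate) of marchantin C | O=COc1ccc2cc1Oc1ccc(cc1)CCc1cccc(OC=O)c1Oc1cccc(c1)CC2 | intermediate
13 | marchantin C | Oc1ccc2cc1Oc1ccc(cc1)CCc1cccc(O)c1Oc1cccc(c1)CC2 | target

Total step count: 5. Longest linear sequence: 5 steps (1 or 2 to 13).

Steps most likely to fail

Risk 1 (step 4). Addition of the phenoxide to the crowded C–F carbon, which is activated by only one formyl group, may be so slow that oligomerisation and base-induced degradation of the aldehydes overtake ring closure. The fallback keeps the same ring-closing bond but replaces SNAr with palladium-catalysed C–O cross-coupling of a chloride. It sets out from 1 (through borane 3) and comes back at 11.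
- Borane 3 is coupled under the conditions of step 1 with purchased 3-bromo-2-chlorobenzaldehyde (O=Cc1cccc(Br)c1Cl). This should give 4-[2-(2-chloro-3-formylphenyl)ethyl]phenyl acetate F1, which is methanolysed in the same flask to 2-chloro-3-[2-(4-hydroxyphenyl)ethyl]benzaldehyde F2.
- SNAr with 6 as in step 2 should give 4-bromo-2-{4-[2-(2-chloro-3-formylphenyl)ethyl]phenoxy}benzaldehyde F3. The chloride is even less prone to self-condensation than the fluoride.
- Coupling with 9 as in step 3, where C–Br reacts before C–Cl with Pd(dppf)Cl2, should give the chloro seco-phenol F4.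
- A Buchwald–Hartwig-type etherification then closes the ring: Pd(OAc)2, tBuXPhos (2-di-tert-butylphosphino-2',4',6'-triisopropylbiphenyl), K3PO4, toluene, 100 °C, slow addition. Zerovalent palladium inserts into the C–Cl bond activated by the ortho formyl group, and the crowding at C2 should favour reductive elimination to 11.

Risk 2 (step 3). Hydride transfer from boron species to the two aldehydes, or slow transmetallation followed by protodeboronation, may erode the coupling. The fallback avoids boron altogether. It sets out from 7 and comes back at 10.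
- Sonogashira coupling of 7 with purchased 3-ethynylphenol (C#Cc1cccc(O)c1) uses Pd(PPh3)2Cl2, copper iodide CuI, Et3N and THF at 50 °C. It should give 2-{4-[2-(2-fluoro-3-formylphenyl)ethyl]phenoxy}-4-[(3-hydroxyphenyl)ethynyl]benzaldehyde F5.
- Chemoselective hydrogenation of the alkyne over Pd/C poisoned with diphenyl sulfide (H2, 1 atm, EtOAc, rt) leaves aromatic aldehydes and the C–F bond alone and should give 10.

Risk 3 (step 5). Hydrogen migration may compete with aryl migration in one of the Criegee adducts, most likely at the crowded ring C formyl group, and would divert material towards over-oxidation at the carbonyl carbon. The fallback removes the migrating hydrogen. It sets out from 11 and comes back at 13.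
- Double Grignard addition (MeMgBr, THF, −78 to 0 °C) should give the macrocyclic bis(1-hydroxyethyl) compound F6 as a mixture of diastereomers of no consequence.
- Dess–Martin oxidation should give the macrocyclic bis(methyl ketone) F7.
- Baeyer–Villiger oxidation (mCPBA, TFA, CH2Cl2), in which aryl reliably migrates ahead of methyl, should give marchantin C diacetate F8.
- Methanolysis (cat. K2CO3, MeOH) should give 13.

Further compounds
F1 | step 4 | 4-[2-(2-chloro-3-formylphenyl)ethyl]phenyl acetate | CC(=O)Oc1ccc(CCc2cccc(C=O)c2Cl)cc1
F2 | step 4 | 2-chloro-3-[2-(4-hydroxyphenyl)ethyl]benzaldehyde | Oc1ccc(CCc2cccc(C=O)c2Cl)cc1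
F3 | step 4 | 4-bromo-2-{4-[2-(2-chloro-3-formylphenyl)ethyl]phenoxy}benzaldehyde | O=Cc1ccc(Br)cc1Oc1ccc(CCc2cccc(C=O)c2Cl)cc1
F4 | step 4 | chloro seco-phenol, 2-{4-[2-(2-chloro-3-formylphenyl)ethyl]phenoxy}-4-[2-(3-hydroxyphenyl)ethyl]benzaldehyde | O=Cc1ccc(CCc2cccc(O)c2)cc1Oc1ccc(CCc2cccc(C=O)c2Cl)cc1
F5 | step 3 | 2-{4-[2-(2-fluoro-3-formylphenyl)ethyl]phenoxy}-4-[(3-hydroxyphenyl)ethynyl]benzaldehyde | O=Cc1ccc(C#Cc2cccc(O)c2)cc1Oc1ccc(CCc2cccc(C=O)c2F)cc1
F6 | step 5 | macrocyclic bis(1-hydroxyethyl) compound (diastereomer mixture) | CC(O)c1ccc2cc1Oc1ccc(cc1)CCc1cccc(C(C)O)c1Oc1cccc(c1)CC2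
F7 | step 5 | macrocyclic bis(methyl ketone) | CC(=O)c1ccc2cc1Oc1ccc(cc1)CCc1cccc(C(C)=O)c1Oc1cccc(c1)CC2
F8 | step 5 | marchantin C diacetate | CC(=O)Oc1ccc2cc1Oc1ccc(cc1)CCc1cccc(OC(C)=O)c1Oc1cccc(c1)CC2
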